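## Retrosynthetic overview

- Target 15 comes from debenzylation of diacetate 14, which comes from syn-diol 13, itself from fluoride cleavage and C6=C7 saturation of the silylene-protected ene-diol 11.
- 11 is cut at the C1–aryl bond (B-alkyl Suzuki–Miyaura) into guaiacyl bromide 9 and the 9-BBN adduct of vinyl dioxasilinane 7.
- 7 comes from asymmetric ring-opening cross-metathesis of the meso silylene-bridged cyclopentene 3 with syringyl styrene 6. The ring C=C is cut and becomes C6=C7 (aryl end) and C2=C1 (vinyl end).
- Rings: both benzene rings are bought. The O–Si–O bridge is closed first on cis-cyclopentenediol 1, the cyclopentene is then opened, and the six-membered dioxasilinane is removed at the diol stage. No carbocycle is ever closed.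
- Feature: C3 and C5 (the two OAc-bearing carbons) are a syn, pseudo-meso (3R,5S) pair. The two chain ends differ only by the extra OMe on the C7 aryl ring, so C2–C6 correspond to the five ring carbons of meso cis-cyclopent-4-ene-1,3-diol, whose two alkene carbons are enantiotopic.

Key step: step 4

Assumption: the sense of enantiotopic-carbon selection on this new substrate cannot be fixed in advance, so the (S)-biphenolate antipode written in step 4 stands for whichever antipode of the molybdenum catalyst delivers (4R,6S)-7; the styryl bond is drawn E, and its geometry is of no consequence because it is saturated in step 7.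

## Route

Step 1
Reactants: 1 cis-cyclopent-4-ene-1,3-diol (meso); 2 di-tert-butylsilyl bis(trifluoromethanesulfonate)
Product: 3 3,3-di-tert-butyl-2,4-dioxa-3-silabicyclo[3.2.1]oct-6-ene (meso; Si bridges the two cis oxygens)
Conditions: 2,6-lutidine, CH2Cl2/DMF, 0 °C to rt, slow addition of 2 under dilution
Reagents that add atoms: none
Why: Cyclic silylene protection of a 1,3-diol: the hydroxyls are cis on the ring and the strongly electrophilic silyl bis(triflate) should close the six-membered O–Si–O bridge under dilution faster than it silylates a second molecule, with no stereocentre changed and the product still meso.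

Step 2
Reactants: 4 syringaldehyde (4-hydroxy-3,5-dimethoxybenzaldehyde)
Product: 5 4-benzyloxy-3,5-dimethoxybenzaldehyde
Conditions: BnBr, K2CO3, DMF, 60 °C
Reagents that add atoms: benzyl bromide, BrCc1ccccc1
Why: Williamson ether synthesis: the phenoxide displaces bromide from benzyl bromide, and the aldehyde is inert to carbonate.

Step 3
Reactants: 5 4-benzyloxy-3,5-dimethoxybenzaldehyde
Product: 6 4-benzyloxy-3,5-dimethoxystyrene
Conditions: Ph3PCH3Br, KOtBu, THF, 0 °C to rt
Reagents that add atoms: methyltriphenylphosphonium bromide, C[P+](c1ccccc1)(c1ccccc1)c1ccccc1.[Br-]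
Why: Wittig methylenation with the non-stabilised ylide converts the aryl aldehyde into the styrene, and the benzyl and methyl ethers do not react.

Step 4
Reactants: 3 3,3-di-tert-butyl-2,4-dioxa-3-silabicyclo[3.2.1]oct-6-ene; 6 4-benzyloxy-3,5-dimethoxystyrene
Product: 7 (4R,6S)-4-[(E)-2-(4-benzyloxy-3,5-dimethoxyphenyl)ethenyl]-2,2-di-tert-butyl-6-ethenyl-1,3,2-dioxasilinane (cis)
Conditions: Mo(N-2,6-iPr2C6H3)(CHCMe2Ph)[(S)-3,3'-tBu2-5,5',6,6'-Me4-biphenyl-2,2'-diolate] (5 mol %), 6 (3 equiv), C6H6, 22 °C, N2
Reagents that add atoms: none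
Why: Proposed new method: the closest known reaction type is the catalytic asymmetric ring-opening cross-metathesis of meso norbornenes and 8-oxabicyclo[3.2.1]oct-6-enes with styrenes, and bicycle 3 has the same bicyclo[3.2.1]oct-6-ene topology but has not been opened in this way. The molybdenum benzylidene formed from 6 adds [2+2] to the ring alkene of 3 from the face of the one-carbon bridge (C8), cycloreversion cleaves the C6=C7 bond of the bicycle, and a second molecule of 6 releases the product with its terminal vinyl group while regenerating the benzylidene. No ring is closed: the cyclopentene is opened and the six-membered 1,3,2-dioxasilinane survives as a chair with both alkenyl groups equatorial, which together with release of the enforced diaxial C–O arrangement should drive the opening and disfavour back-closure and oligomerisation. No new stereocentre is created; the two carbinol carbons keep their cis relation and receive their absolute sense from the chiral biphenolate ligand, which decides which enantiotopic alkene carbon becomes the styryl carbon. The selectivity needed is this enantiotopic-carbon discrimination, supported by approach to the exo face (the other face is shielded by a tert-butyl group on silicon) and by the excess of 6, which keeps the benzylidene as chain carrier so that the styryl/vinyl product forms and not oligomers.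

Step 5
Reactants: 8 4-bromo-2-methoxyphenol
Product: 9 1-benzyloxy-4-bromo-2-methoxybenzene
Conditions: BnBr, K2CO3, acetone, reflux
Reagents that add atoms: benzyl bromide, BrCc1ccccc1
Why: Williamson ether synthesis on the phenoxide; the aryl bromide is inert under these conditions.

Step 6
Reactants: 7 (4R,6S)-4-[(E)-2-(4-benzyloxy-3,5-dimethoxyphenyl)ethenyl]-2,2-di-tert-butyl-6-ethenyl-1,3,2-dioxasilinane; 9 1-benzyloxy-4-bromo-2-methoxybenzene
Product: 11 (4R,6R)-4-[(E)-2-(4-benzyloxy-3,5-dimethoxyphenyl)ethenyl]-6-[2-(4-benzyloxy-3-methoxyphenyl)ethyl]-2,2-di-tert-butyl-1,3,2-dioxasilinane, via B-alkyl-9-BBN borane 10 (not isolated)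
Conditions: 9-BBN (1.2 equiv), THF, 0 °C to rt; then 9, PdCl2(dppf) (5 mol %), AsPh3, Cs2CO3, DMF/H2O, rt to 50 °C
Reagents that add atoms: 9-borabicyclo[3.3.1]nonane (9-BBN), B1C2CCCC1CCC2 (its boron and ring carbons are held only in 10 and leave again on coupling; product 11 keeps one hydrogen from it)
Why: Hydroboration with 9-BBN is selective for the monosubstituted alkene over the 1,2-disubstituted styryl alkene and puts boron on the terminal carbon, and the B-alkyl Suzuki–Miyaura coupling of that borane with the aryl bromide forms the C1–aryl bond under a mild carbonate base that the silylene should tolerate, with neither carbinol centre involved.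

Step 7
Reactants: 11 (4R,6R)-4-[(E)-2-(4-benzyloxy-3,5-dimethoxyphenyl)ethenyl]-6-[2-(4-benzyloxy-3-methoxyphenyl)ethyl]-2,2-di-tert-butyl-1,3,2-dioxasilinane
Product: 12 (4S,6R)-4-[2-(4-benzyloxy-3,5-dimethoxyphenyl)ethyl]-6-[2-(4-benzyloxy-3-methoxyphenyl)ethyl]-2,2-di-tert-butyl-1,3,2-dioxasilinane
Conditions: TsNHNH2 (excess, in portions), NaOAc, DME/H2O, reflux
Reagents that add atoms: none
Why: Diimide reduction: concerted syn transfer of two hydrogens from HN=NH saturates C6=C7 without the hydrogenolysis of benzyl ethers or of the allylic C–O bond that a palladium-catalysed hydrogenation would risk, and the stereocentres are untouched (only the descriptor at C5 changes).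

Step 8
Reactants: 12 (4S,6R)-4-[2-(4-benzyloxy-3,5-dimethoxyphenyl)ethyl]-6-[2-(4-benzyloxy-3-methoxyphenyl)ethyl]-2,2-di-tert-butyl-1,3,2-dioxasilinane
Product: 13 (3R,5S)-1-(4-benzyloxy-3-methoxyphenyl)-7-(4-benzyloxy-3,5-dimethoxyphenyl)heptane-3,5-diol
Conditions: HF·pyridine, THF/pyridine, 0 °C to rt
Reagents that add atoms: none
Why: Fluoride-mediated desilylation: both Si–O bonds are cleaved with formation of Si–F bonds to free the syn-diol, while aryl benzyl and methyl ethers are inert to HF·pyridine.

Step 9
Reactants: 13 (3R,5S)-1-(4-benzyloxy-3-methoxyphenyl)-7-(4-benzyloxy-3,5-dimethoxyphenyl)heptane-3,5-diol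
Product: 14 (3R,5S)-1-(4-benzyloxy-3-methoxyphenyl)-7-(4-benzyloxy-3,5-dimethoxyphenyl)heptane-3,5-diyl diacetate
Conditions: Ac2O, pyridine, DMAP (cat.), CH2Cl2, rt
Reagents that add atoms: acetic anhydride, CC(=O)OC(C)=O
Why: DMAP-catalysed acylation esterifies both secondary alcohols with retention, since no C–O bond at a stereocentre is broken.

Step 10
Reactants: 14 (3R,5S)-1-(4-benzyloxy-3-methoxyphenyl)-7-(4-benzyloxy-3,5-dimethoxyphenyl)heptane-3,5-diyl diacetate
Product: 15 (3R,5S)-1-(4-hydroxy-3-methoxyphenyl)-7-(4-hydroxy-3,5-dimethoxyphenyl)heptane-3,5-diyl diacetate (target)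
Conditions: H2 (1 atm), Pd/C, EtOAc, rt
Reagents that add atoms: none
Why: Hydrogenolysis of the two aryl benzyl ethers frees both phenols, while alkyl acetates, aryl methyl ethers and the saturated chain are stable under neutral conditions, so the (3R,5S) configuration should be carried through unchanged.

## Compound list

1 | cis-cyclopent-4-ene-1,3-diol (meso) | C1=C[C@@H](O)C[C@H]1O | starting material
2 | di-tert-butylsilyl bis(trifluoromethanesulfonate) | CC(C)(C)[Si](OS(=O)(=O)C(F)(F)F)(OS(=O)(=O)C(F)(F)F)C(C)(C)C | starting material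
3 | 3,3-di-tert-butyl-2,4-dioxa-3-silabicyclo[3.2.1]oct-6-ene (meso) | C1=C[C@@H]2C[C@H]1O[Si](C(C)(C)C)(C(C)(C)C)O2 | intermediate
4 | syringaldehyde | COc1cc(C=O)cc(OC)c1O | starting material
5 | 4-benzyloxy-3,5-dimethoxybenzaldehyde | COc1cc(C=O)cc(OC)c1OCc1ccccc1 | intermediate
6 | 4-benzyloxy-3,5-dimethoxystyrene | C=Cc1cc(OC)c(OCc2ccccc2)c(OC)c1 | intermediate
7 | (4R,6S)-4-[(E)-2-(4-benzyloxy-3,5-dimethoxyphenyl)ethenyl]-2,2-di-tert-butyl-6-ethenyl-1,3,2-dioxasilinane | C=C[C@@H]1C[C@H](/C=C/c2cc(OC)c(OCc3ccccc3)c(OC)c2)O[Si](C(C)(C)C)(C(C)(C)C)O1 | intermediate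
8 | 4-bromo-2-methoxyphenol | COc1cc(Br)ccc1O | starting material
9 | 1-benzyloxy-4-bromo-2-methoxybenzene | COc1cc(Br)ccc1OCc1ccccc1 | intermediate
10 | B-alkyl-9-BBN borane from the vinyl group of 7 (boron on the terminal carbon) | C(C[C@@H]1C[C@H](/C=C/c2cc(OC)c(OCc3ccccc3)c(OC)c2)O[Si](C(C)(C)C)(C(C)(C)C)O1)B1C2CCCC1CCC2 | intermediate
11 | (4R,6R)-4-[(E)-2-(4-benzyloxy-3,5-dimethoxyphenyl)ethenyl]-6-[2-(4-benzyloxy-3-methoxyphenyl)ethyl]-2,2-di-tert-butyl-1,3,2-dioxasilinane | COc1cc(CC[C@@H]2C[C@H](/C=C/c3cc(OC)c(OCc4ccccc4)c(OC)c3)O[Si](C(C)(C)C)(C(C)(C)C)O2)ccc1OCc1ccccc1 | intermediate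
12 | (4S,6R)-4-[2-(4-benzyloxy-3,5-dimethoxyphenyl)ethyl]-6-[2-(4-benzyloxy-3-methoxyphenyl)ethyl]-2,2-di-tert-butyl-1,3,2-dioxasilinane | COc1cc(CC[C@@H]2C[C@H](CCc3cc(OC)c(OCc4ccccc4)c(OC)c3)O[Si](C(C)(C)C)(C(C)(C)C)O2)ccc1OCc1ccccc1 | intermediate
13 | (3R,5S)-1-(4-benzyloxy-3-methoxyphenyl)-7-(4-benzyloxy-3,5-dimethoxyphenyl)heptane-3,5-diol | COc1cc(CC[C@H](C[C@H](CCc2cc(OC)c(OCc3ccccc3)c(OC)c2)O)O)ccc1OCc1ccccc1 | intermediate
14 | (3R,5S)-1-(4-benzyloxy-3-methoxyphenyl)-7-(4-benzyloxy-3,5-dimethoxyphenyl)heptane-3,5-diyl diacetate | COc1cc(CC[C@H](C[C@H](CCc2cc(OC)c(OCc3ccccc3)c(OC)c2)OC(C)=O)OC(C)=O)ccc1OCc1ccccc1 | intermediate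
15 | (3R,5S)-1-(4-hydroxy-3-methoxyphenyl)-7-(4-hydroxy-3,5-dimethoxyphenyl)heptane-3,5-diyl diacetate | COc1cc(CC[C@H](C[C@H](CCc2cc(OC)c(O)c(OC)c2)OC(C)=O)OC(C)=O)ccc1O | target

## Count and risks

Total step count: 10. Longest linear sequence: 8 steps (4 → 5 → 6 → 7 → 11 → 12 → 13 → 14 → 15, that is steps 2, 3, 4, 6, 7, 8, 9, 10).

**Step 4 (Proposed new method).** The ring opening may be slow or reversible because the silylene-bridged cyclopentene carries less strain than a norbornene, which would lead to oligomerisation. The discrimination between the enantiotopic alkene carbons may be weak. The vinyl group may react further by secondary cross-metathesis.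

Fallback by known chemistry, setting out from 9 and 5 and coming back at 13: Heck arylation of allyl alcohol with 9 (Pd(OAc)2, Bu4NCl, NaHCO3, DMF, 80 °C) gives 3-(4-benzyloxy-3-methoxyphenyl)propanal F1. Claisen–Schmidt condensation of 5 with acetone (aqueous NaOH) gives (E)-4-(4-benzyloxy-3,5-dimethoxyphenyl)but-3-en-2-one F2. Conjugate reduction of F2 with [(Ph3P)CuH]6 gives 4-(4-benzyloxy-3,5-dimethoxyphenyl)butan-2-one F3. The boron enolate of F3, formed on the methyl side with Ipc2BCl/Et3N (the antipode that leads to the R carbinol), adds to F1 in an asymmetric aldol reaction to give (R)-7-(4-benzyloxy-3-methoxyphenyl)-1-(4-benzyloxy-3,5-dimethoxyphenyl)-5-hydroxyheptan-3-one F4. Narasaka–Prasad syn reduction (Et2BOMe, NaBH4, THF/MeOH, −78 °C) should then give diol 13, which continues with step 9. This path also bypasses step 1, should the bridged silylene form only as oligomers.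

**Step 6.** The borane may also add to the styryl alkene, transmetalation of the alkylborane may be slow so that β-hydride elimination or protodeboronation takes over, and the basic aqueous medium may open the silylene.

Fallback, setting out from 7 and 9 and coming back at 12: Mizoroki–Heck arylation of the terminal vinyl group of 7 with 9 (Pd(OAc)2, P(o-tol)3, NaOAc, DMF, 100 °C) should give (4R,6S)-4-[(E)-2-(4-benzyloxy-3,5-dimethoxyphenyl)ethenyl]-6-[(E)-2-(4-benzyloxy-3-methoxyphenyl)ethenyl]-2,2-di-tert-butyl-1,3,2-dioxasilinane F5. Both styryl bonds are then saturated together by homogeneous hydrogenation (H2, RhCl(PPh3)3, benzene/EtOH), which leaves benzyl ethers intact, to give 12, which continues with step 8.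

**Step 7.** Saturation may stay incomplete, because diimide disproportionates faster than it reduces a conjugated, electron-rich 1,2-disubstituted alkene that is shielded by the silylene.

Fallback, setting out from 11 and coming back at 13: the silylene is removed first (HF·pyridine, THF) to give (3R,5R,E)-1-(4-benzyloxy-3-methoxyphenyl)-7-(4-benzyloxy-3,5-dimethoxyphenyl)hept-6-ene-3,5-diol F6. Its allylic hydroxyl then directs a homogeneous hydrogenation with [Ir(cod)(PCy3)(py)]PF6 under H2 in CH2Cl2, which spares benzyl ethers, to give 13, which continues with step 9.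

## Further compounds

F1 | step 4 | 3-(4-benzyloxy-3-methoxyphenyl)propanal | COc1cc(CCC=O)ccc1OCc1ccccc1
F2 | step 4 | (E)-4-(4-benzyloxy-3,5-dimethoxyphenyl)but-3-en-2-one | CC(=O)/C=C/c1cc(OC)c(OCc2ccccc2)c(OC)c1
F3 | step 4 | 4-(4-benzyloxy-3,5-dimethoxyphenyl)butan-2-one | CC(=O)CCc1cc(OC)c(OCc2ccccc2)c(OC)c1
F4 | step 4 | (R)-7-(4-benzyloxy-3-methoxyphenyl)-1-(4-benzyloxy-3,5-dimethoxyphenyl)-5-hydroxyheptan-3-one | COc1cc(CC[C@H](CC(=O)CCc2cc(OC)c(OCc3ccccc3)c(OC)c2)O)ccc1OCc1ccccc1
F5 | step 6 | (4R,6S)-4-[(E)-2-(4-benzyloxy-3,5-dimethoxyphenyl)ethenyl]-6-[(E)-2-(4-benzyloxy-3-methoxyphenyl)ethenyl]-2,2-di-tert-butyl-1,3,2-dioxasilinane | COc1cc(/C=C/[C@@H]2C[C@H](/C=C/c3cc(OC)c(OCc4ccccc4)c(OC)c3)O[Si](C(C)(C)C)(C(C)(C)C)O2)ccc1OCc1ccccc1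
F6 | step 7 | (3R,5R,E)-1-(4-benzyloxy-3-methoxyphenyl)-7-(4-benzyloxy-3,5-dimethoxyphenyl)hept-6-ene-3,5-diol | COc1cc(CC[C@H](C[C@H](/C=C/c2cc(OC)c(OCc3ccccc3)c(OC)c2)O)O)ccc1OCc1ccccc1
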